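## Retrosynthetic overview

1. Ring B (eight-membered) is closed last: the tetrasubstituted C=C comes from an intramolecular McMurry coupling of a cyclopentanone with a methyl ketone (20 → 23).
2. Ring A is bought as 2-bromo-3-methylcyclopentenone and joined to a decalin aldehyde by Ni/Cr coupling; an OH-directed syn-hydrogenation then sets the cis methyl/side-chain pair.
3. The four-carbon arm on the decalin comes from a secondary decalin radical adding to methyl vinyl ketone; the quaternary carbon next to the carbinol comes from acylation and axial methylation of decalone 9.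
4. Key step: ring D and its gem-dimethyl carbon are closed by an Fe–H hydrogen-atom-transfer radical cyclisation of an isopropenyl chain onto an exocyclic enone (7 → 9).
5. Ring order: C (3-methylcyclohexenone) → D → A (attached) → B.

Assumption: where a chiral ligand is used (steps 1 and 8), the antipode that gives the drawn configuration is taken; compounds 2 and 18 are treated as catalogue chemicals.

## Route

Step 1
Reactants: 1 3-methylcyclohex-2-en-1-one; 2 4-bromo-2-methylbut-1-ene
Product: 7 (R)-3-methyl-3-(3-methylbut-3-en-1-yl)-2-methylidenecyclohexan-1-one, via Grignard reagent 3 (not isolated), via magnesium enolate 4 (not isolated), via Mannich base 5 (not isolated), via ammonium iodide 6 (not isolated)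
Conditions: 2, Mg, Et2O; then 1, Cu(OTf)2 (3 mol%), chiral NHC·HBF4 (4 mol%), Et2O, -30 °C; then CH2=NMe2+ I-, THF, -30 °C to rt; then MeI; then DBU, rt (one pot)
Reagents that add atoms: Eschenmoser's salt (N,N-dimethylmethyleneiminium iodide), C=[N+](C)C.[I-]
Why: Cu–NHC-catalysed asymmetric conjugate addition of the Grignard reagent builds the quaternary stereocentre under ligand control (R); the regiodefined magnesium enolate is trapped by Eschenmoser's salt (Mannich reaction), and quaternisation followed by Hofmann-type elimination gives the exocyclic enone.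

Step 2
Reactants: 7 (R)-3-methyl-3-(3-methylbut-3-en-1-yl)-2-methylidenecyclohexan-1-one
Product: 9 (4aR,8aR)-4a,7,7-trimethyloctahydronaphthalen-1(2H)-one (trans-fused), via cis-fused epimer 8 (not isolated)
Conditions: Fe(acac)3 (0.3 equiv), PhSiH3, EtOH/(CH2OH)2, 60 °C, 0.01 M; then NaOMe, MeOH, rt
Reagents that add atoms: none
Why: Fe–H hydrogen-atom transfer (Mukaiyama-type MHAT) to the electron-rich isopropenyl group gives a tertiary radical that closes ring D by intramolecular Giese addition to the enone CH2, creating the gem-dimethyl carbon; the ring-fusion CH is alpha to the ketone and is equilibrated by methoxide to the trans-decalone (estimated about 4:1, cis isomer recycled).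

Step 3
Reactants: 9 (4aR,8aR)-4a,7,7-trimethyloctahydronaphthalen-1(2H)-one
Product: 11 methyl (2S,4aS,8aR)-2,4a,7,7-tetramethyl-1-oxodecahydronaphthalene-2-carboxylate, via sodium enolate 10 (not isolated)
Conditions: NaH, (MeO)2CO, THF, reflux; then MeI, rt to 50 °C
Reagents that add atoms: dimethyl carbonate, COC(=O)OC; iodomethane, CI
Why: Claisen-type C-acylation occurs at the only CH2 next to the ketone, and the β-keto ester enolate is C-methylated by axial attack on the face opposite the angular methyl (chair-like transition state, no syn-axial methyl on that face), giving axial CH3 and equatorial ester; the ring fusion stays trans because every cis-fused form has a syn-diaxial C/C contact.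

Step 4
Reactants: 11 methyl (2S,4aS,8aR)-2,4a,7,7-tetramethyl-1-oxodecahydronaphthalene-2-carboxylate
Product: 12 methyl (2S,4aS,8aR)-1-hydroxy-2,4a,7,7-tetramethyldecahydronaphthalene-2-carboxylate (mixture of C-1 epimers)
Conditions: NaBH4, MeOH/THF, 0 °C to rt
Reagents that add atoms: none
Why: Borohydride reduction of the hindered ketone leaves the ester intact; the carbinol configuration does not matter because C-1 becomes a planar radical in step 5.

Step 5
Reactants: 12 methyl (2S,4aS,8aR)-1-hydroxy-2,4a,7,7-tetramethyldecahydronaphthalene-2-carboxylate; 13 but-3-en-2-one (methyl vinyl ketone)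
Product: 15 methyl (1S,2S,4aS,8aS)-2,4a,7,7-tetramethyl-1-(3-oxobutyl)decahydronaphthalene-2-carboxylate, via benzoxazoline adduct 14 (not isolated)
Conditions: 5,7-di-tert-butyl-3-phenylbenzoxazolium BF4, pyridine, t-BuOMe, rt; then 13 (5 equiv), [Ir(ppy)2(dtbbpy)]PF6 (1 mol%), quinuclidine (cat.), DMSO, blue LED, rt
Reagents that add atoms: none
Why: Photoredox deoxygenative Giese reaction: the oxidised NHC–alcohol adduct fragments to the secondary C-1 radical, which adds to the enone from the face opposite the syn-axial angular methyl, so the new chain is equatorial (1S).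

Step 6
Reactants: 15 methyl (1S,2S,4aS,8aS)-2,4a,7,7-tetramethyl-1-(3-oxobutyl)decahydronaphthalene-2-carboxylate
Product: 16 4-[(1S,2S,4aS,8aS)-2-(hydroxymethyl)-2,4a,7,7-tetramethyldecahydronaphthalen-1-yl]butan-2-ol (mixture of side-chain carbinol epimers)
Conditions: LiAlH4, THF, 0 °C to reflux
Reagents that add atoms: none
Why: Hydride reduction converts the neopentyl ester into the primary alcohol (the ketone is reduced as well and restored in step 7); the only new stereocentre is removed again.

Step 7
Reactants: 16 4-[(1S,2S,4aS,8aS)-2-(hydroxymethyl)-2,4a,7,7-tetramethyldecahydronaphthalen-1-yl]butan-2-ol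
Product: 17 (1S,2S,4aS,8aS)-2,4a,7,7-tetramethyl-1-(3-oxobutyl)decahydronaphthalene-2-carbaldehyde
Conditions: Dess–Martin periodinane (3 equiv), CH2Cl2, rt
Reagents that add atoms: none
Why: Dess–Martin oxidation of both alcohols gives the methyl ketone and an α-quaternary aldehyde that cannot epimerise.

Step 8
Reactants: 17 (1S,2S,4aS,8aS)-2,4a,7,7-tetramethyl-1-(3-oxobutyl)decahydronaphthalene-2-carbaldehyde; 18 2-bromo-3-methylcyclopent-2-en-1-one
Product: 19 2-{(S)-hydroxy[(1S,2S,4aS,8aS)-2,4a,7,7-tetramethyl-1-(3-oxobutyl)decahydronaphthalen-2-yl]methyl}-3-methylcyclopent-2-en-1-one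
Conditions: CrCl2 (4 equiv), chiral oxazoline–sulfonamide ligand (Kishi type), Et3N, NiCl2·dmp (10 mol%), THF, rt
Reagents that add atoms: none
Why: Nozaki–Hiyama–Kishi coupling (Ni oxidative addition, transmetalation to Cr(III)) adds the vinyl group to the aldehyde only, leaving both ketones; the aldehyde has almost no facial bias (an axial CH3 and a ring CH2 flank it alike), so the carbinol configuration is set by the chiral Cr–sulfonamide complex.

Step 9
Reactants: 19 2-{(S)-hydroxy[(1S,2S,4aS,8aS)-2,4a,7,7-tetramethyl-1-(3-oxobutyl)decahydronaphthalen-2-yl]methyl}-3-methylcyclopent-2-en-1-one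
Product: 20 (2R,3S)-2-{(R)-hydroxy[(1S,2S,4aS,8aS)-2,4a,7,7-tetramethyl-1-(3-oxobutyl)decahydronaphthalen-2-yl]methyl}-3-methylcyclopentan-1-one
Conditions: [Ir(cod)(PCy3)(py)]BArF (5 mol%), H2 (30 bar), CH2Cl2, rt; filtration through neutral alumina
Reagents that add atoms: none
Why: Hydroxyl-directed syn-hydrogenation (Crabtree-type catalyst): in the A(1,3)-minimised conformer the carbinol H lies in the enone plane and the OH face is also the face away from the quaternary decalin carbon, so both hydrogens add there, giving the cis methyl/side-chain pair with the (2R,3S) configuration.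

Step 10
Reactants: 20 (2R,3S)-2-{(R)-hydroxy[(1S,2S,4aS,8aS)-2,4a,7,7-tetramethyl-1-(3-oxobutyl)decahydronaphthalen-2-yl]methyl}-3-methylcyclopentan-1-one
Product: 23 target CNP0399382.1 (5-8-6-6 tetracyclic alcohol), via silylated diketone 21 (not isolated), via silylated cyclooctene 22 (not isolated)
Conditions: N-(trimethylsilyl)imidazole, CH2Cl2, rt, concentrate; syringe-pump addition (30 h) to TiCl3(DME)1.5, Zn–Cu, DME, reflux; then 1 M HCl, THF, rt
Reagents that add atoms: none
Why: McMurry reaction: low-valent titanium couples the two ketyl radicals to a titanium pinacolate that is deoxygenated to the tetrasubstituted alkene; ring closure fixes the alkene geometry, high dilution favours the eight-membered ring, the TMS ether guards against retro-aldol cleavage, and no new stereocentre is formed.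

## Compound list

1 | 3-methylcyclohex-2-en-1-one | CC1=CC(=O)CCC1 | starting material
2 | 4-bromo-2-methylbut-1-ene | C=C(C)CCBr | starting material
3 | (3-methylbut-3-en-1-yl)magnesium bromide | C=C(C)CC[Mg]Br | intermediate
4 | bromomagnesium (R)-3-methyl-3-(3-methylbut-3-en-1-yl)cyclohex-1-en-1-olate | C=C(C)CC[C@@]1(C)CCCC(O[Mg]Br)=C1 | intermediate
5 | (3R)-2-[(dimethylamino)methyl]-3-methyl-3-(3-methylbut-3-en-1-yl)cyclohexan-1-one (C-2 epimers) | C=C(C)CC[C@@]1(C)CCCC(=O)C1CN(C)C | intermediate
6 | N,N,N-trimethylammonium iodide derived from 5 | C=C(C)CC[C@@]1(C)CCCC(=O)C1C[N+](C)(C)C.[I-] | intermediate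
7 | (R)-3-methyl-3-(3-methylbut-3-en-1-yl)-2-methylidenecyclohexan-1-one | C=C(C)CC[C@@]1(C)CCCC(=O)C1=C | intermediate
8 | (4aR,8aS)-4a,7,7-trimethyloctahydronaphthalen-1(2H)-one (cis-fused) | O=C1CCC[C@]2(C)CCC(C)(C)C[C@H]12 | intermediate
9 | (4aR,8aR)-4a,7,7-trimethyloctahydronaphthalen-1(2H)-one (trans-fused) | O=C1CCC[C@]2(C)CCC(C)(C)C[C@@H]12 | intermediate
10 | sodium enolate of methyl (4aS,8aR)-4a,7,7-trimethyl-1-oxodecahydronaphthalene-2-carboxylate | COC(=O)C1=C([O-])[C@@H]2CC(C)(C)CC[C@@]2(C)CC1.[Na+] | intermediate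
11 | methyl (2S,4aS,8aR)-2,4a,7,7-tetramethyl-1-oxodecahydronaphthalene-2-carboxylate | COC(=O)[C@@]1(C)CC[C@]2(C)CCC(C)(C)C[C@H]2C1=O | intermediate
12 | methyl (2S,4aS,8aR)-1-hydroxy-2,4a,7,7-tetramethyldecahydronaphthalene-2-carboxylate (C-1 epimers, C-1 left undefined) | COC(=O)[C@@]1(C)CC[C@]2(C)CCC(C)(C)C[C@H]2C1O | intermediate
13 | but-3-en-2-one | CC(=O)C=C | starting material
14 | 2-alkoxy-5,7-di-tert-butyl-3-phenyl-2,3-dihydrobenzoxazole adduct of 12 | COC(=O)[C@@]1(C)CC[C@]2(C)CCC(C)(C)C[C@H]2C1OC1Oc2c(cc(cc2C(C)(C)C)C(C)(C)C)N1c1ccccc1 | intermediate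
15 | methyl (1S,2S,4aS,8aS)-2,4a,7,7-tetramethyl-1-(3-oxobutyl)decahydronaphthalene-2-carboxylate | COC(=O)[C@@]1(C)CC[C@]2(C)CCC(C)(C)C[C@H]2[C@@H]1CCC(C)=O | intermediate
16 | 4-[(1S,2S,4aS,8aS)-2-(hydroxymethyl)-2,4a,7,7-tetramethyldecahydronaphthalen-1-yl]butan-2-ol (side-chain carbinol undefined) | OC[C@@]1(C)CC[C@]2(C)CCC(C)(C)C[C@H]2[C@@H]1CCC(C)O | intermediate
17 | (1S,2S,4aS,8aS)-2,4a,7,7-tetramethyl-1-(3-oxobutyl)decahydronaphthalene-2-carbaldehyde | O=C[C@@]1(C)CC[C@]2(C)CCC(C)(C)C[C@H]2[C@@H]1CCC(C)=O | intermediate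
18 | 2-bromo-3-methylcyclopent-2-en-1-one | CC1=C(Br)C(=O)CC1 | starting material
19 | 2-{(S)-hydroxy[(1S,2S,4aS,8aS)-2,4a,7,7-tetramethyl-1-(3-oxobutyl)decahydronaphthalen-2-yl]methyl}-3-methylcyclopent-2-en-1-one | CC1=C(C(=O)CC1)[C@@H](O)[C@@]1(C)CC[C@]2(C)CCC(C)(C)C[C@H]2[C@@H]1CCC(C)=O | intermediate
20 | (2R,3S)-2-{(R)-hydroxy[(1S,2S,4aS,8aS)-2,4a,7,7-tetramethyl-1-(3-oxobutyl)decahydronaphthalen-2-yl]methyl}-3-methylcyclopentan-1-one | O=C1CC[C@H](C)[C@@H]1[C@@H](O)[C@@]1(C)CC[C@]2(C)CCC(C)(C)C[C@H]2[C@@H]1CCC(C)=O | intermediate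
21 | trimethylsilyl ether of 20 | O=C1CC[C@H](C)[C@@H]1[C@@H](O[Si](C)(C)C)[C@@]1(C)CC[C@]2(C)CCC(C)(C)C[C@H]2[C@@H]1CCC(C)=O | intermediate
22 | trimethylsilyl ether of 23 | C/C1=C2\CC[C@H](C)[C@@H]2[C@@H](O[Si](C)(C)C)[C@@]2(C)CC[C@]3(C)CCC(C)(C)C[C@H]3[C@@H]2CC1 | intermediate
23 | CNP0399382.1: cyclopentane (ring A) fused to a cyclooctene (ring B, tetrasubstituted C=C bearing CH3) fused to a trans-decalin (rings C/D); CIP: ring-A CH(CH3) S, A/B ring-fusion CH S, CHOH R, adjacent C(CH3) S, angular C(CH3) S, both decalin CH S | C/C1=C2\CC[C@H](C)[C@@H]2[C@@H](O)[C@@]2(C)CC[C@]3(C)CCC(C)(C)C[C@H]3[C@@H]2CC1 | target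

## Step count and risks

Total step count: 10. Longest linear sequence: 10 steps (1 → 23); compounds 2, 13 and 18 enter this line directly.

Three steps most likely to fail:

Step 10 (McMurry closure of the eight-membered ring to a tetrasubstituted alkene). The risks are a low cyclisation yield and epimerisation of the ketone α-carbon before coupling. The fallback sets out from 21 and splits the coupling into two milder stages. SmI2/HMPA in THF at room temperature gives the pinacol, the cis-1,2-diol trimethylsilyl ether F6. Thiocarbonyldiimidazole converts it into the cyclic thionocarbonate F7. Corey–Hopkins elimination with 1,3-dimethyl-2-phenyl-1,3,2-diazaphospholidine at 40 °C then gives the silylated cyclooctene, where the fallback comes back to the route at 22.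

Step 8 (Ni/Cr coupling of an α-bromoenone with a neopentyl aldehyde under ligand control). The risks are sluggish coupling and a poor diastereomer ratio at the carbinol. The fallback sets out from 18, which is protected with ethylene glycol/TsOH as the bromo ketal 6-bromo-7-methyl-1,4-dioxaspiro[4.4]non-6-ene F4. Bromine–lithium exchange (t-BuLi, -78 °C) and transmetalation with ClTi(OiPr)3 give an aldehyde-selective vinyl titanium reagent, which is added to 17. This gives the ketal-protected carbinol F5 as a separable epimer pair. Mild hydrolysis (PPTS, aqueous acetone) of the correct epimer comes back to the route at 19.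

Step 5 (radical addition of a hindered secondary radical to methyl vinyl ketone). The risks are low yield and the wrong configuration at C-1. The fallback sets out from 11 and uses polar chemistry under thermodynamic control. Horner–Wittig reaction with lithiated (methoxymethyl)diphenylphosphine oxide gives the enol ether F1. Acid hydrolysis and base equilibration give the equatorial aldehyde methyl 1-formyl-2,4a,7,7-tetramethyldecahydronaphthalene-2-carboxylate F2. Wittig reaction with (acetylmethylene)triphenylphosphorane gives the enone F3, and hydrogenation over Pd/C comes back to the route at 15.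

## Further compounds

F1 | step 5 | methyl (2S,4aS,8aR)-1-(methoxymethylidene)-2,4a,7,7-tetramethyldecahydronaphthalene-2-carboxylate (E/Z) | COC(=O)[C@@]1(C)CC[C@]2(C)CCC(C)(C)C[C@H]2C1=COC
F2 | step 5 | methyl 1-formyl-2,4a,7,7-tetramethyldecahydronaphthalene-2-carboxylate (equatorial CHO, ring configuration as in 15) | COC(=O)[C@@]1(C)CC[C@]2(C)CCC(C)(C)C[C@H]2[C@@H]1C=O
F3 | step 5 | methyl 2,4a,7,7-tetramethyl-1-[(E)-3-oxobut-1-en-1-yl]decahydronaphthalene-2-carboxylate (ring configuration as in 15) | COC(=O)[C@@]1(C)CC[C@]2(C)CCC(C)(C)C[C@H]2[C@@H]1/C=C/C(C)=O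
F4 | step 8 | 6-bromo-7-methyl-1,4-dioxaspiro[4.4]non-6-ene | CC1=C(Br)C2(CC1)OCCO2
F5 | step 8 | ethylene ketal of 19 at the cyclopentenone carbonyl | CC1=C(C2(CC1)OCCO2)[C@@H](O)[C@@]1(C)CC[C@]2(C)CCC(C)(C)C[C@H]2[C@@H]1CCC(C)=O
F6 | step 10 | cis-1,2-diol (pinacol) corresponding to 22, diol carbons undefined | CC1(O)C2(O)CC[C@H](C)[C@@H]2[C@@H](O[Si](C)(C)C)[C@@]2(C)CC[C@]3(C)CCC(C)(C)C[C@H]3[C@@H]2CC1
F7 | step 10 | cyclic thionocarbonate of F6 | CC1(OC(=S)O5)C25CC[C@H](C)[C@@H]2[C@@H](O[Si](C)(C)C)[C@@]2(C)CC[C@]3(C)CCC(C)(C)C[C@H]3[C@@H]2CC1
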